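**Assumption:** 6, 7, 16 and 28 are taken as purchasable (28 freshly distilled); locants C1–C20 for the larger intermediates follow the ent-kaurane numbering of the target (C1 ketone, C5 bearing C6, C7 lactone carbonyl, C20 lactone CH2). Where a name and a SMILES string differ, the SMILES string is the intended structure.

## Retrosynthetic overview

1. 38 ⇐ exo-face dihydroxylation of the C16=C17 methylidene, after late C2=C3 desaturation and PMB removal on tetracyclic lactone 34.
2. Ring D ⇐ 5-exo vinyl-radical closure (C16–C13); ring C ⇐ RCM of the C8/C9 diallyl pair; C8 quaternary centre and C15 carbinol ⇐ conjugate allylation–Mukaiyama aldol on unsaturated spirolactone 27.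
3. 27 ⇐ oxidative lactonisation of keto diol 24, whose C9–C10 bond and C10 quaternary centre come from the key semipinacol 1,2-alkenyl shift (C1→C10) of epoxy alcohol 21.
4. 21 ⇐ epoxy ketone 14 + (Z)-alkenyl metal (from prop-2-yn-1-ol by carbomagnesiation); 14 ⇐ enantioselective conjugate oxymethylation/methylenation of enone 5 (isobutyraldehyde + methyl vinyl ketone).
5. Ring order: A, then the spiro δ-lactone, then C, then D.

## Route

**Step 1**
Reactants: 1 2-methylpropanal; 2 but-3-en-2-one
Product: 5 4,4-dimethylcyclohex-2-en-1-one, via keto aldehyde 3 (not isolated), via ketol 4 (not isolated)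
Conditions: H2SO4 (cat.), PhH, 45 °C then reflux (Dean–Stark)
Reagents that add atoms: none
Why: Acid-catalysed Robinson annulation (Michael addition of the aldehyde enol to the enone, then intramolecular aldol condensation); no stereocentre is formed.

**Step 2**
Reactants: 5 4,4-dimethylcyclohex-2-en-1-one; 6 1-[(chloromethoxy)methyl]-4-methoxybenzene; 7 N,N-dimethylmethylideneammonium chloride
Product: 12 (3R)-3-{[(4-methoxybenzyl)oxy]methyl}-4,4-dimethyl-2-methylidenecyclohexan-1-one, via Grignard reagent 8 (not isolated), via magnesium enolate 9 (not isolated), via Mannich base 10 (not isolated), via methiodide 11 (not isolated)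
Conditions: 6, Mg, THF, −20 °C; CuBr·SMe2 (5 mol %), 1-[2-(diphenylphosphino)ferrocenyl]ethyldicyclohexylphosphine (Josiphos, 6 mol %, one enantiomer), t-BuOMe, −60 °C, slow addition of 8 to 5; then 7, −60 → 0 °C; then MeI, rt; then aq NaHCO3, CH2Cl2
Reagents that add atoms: none
Why: Proposed new method: a copper-catalysed enantioselective conjugate addition of an α-alkoxymethyl Grignard reagent, in which 8 transmetalates to the chiral monovalent copper–diphosphine complex, the enone is π-complexed, enantio-determining oxidative addition at the β-carbon gives a trivalent copper enolate and reductive elimination sets C5 (3R; the ligand antipode is chosen accordingly), after which the regiodefined magnesium enolate is trapped by the iminium salt (Mannich) and quaternisation/E1cB elimination reveals the methylidene; the closest known reaction types are the Cu/ferrocenyl-diphosphine conjugate addition of simple primary alkyl Grignard reagents to cyclohexenones and the racemic cuprate additions of alkoxymethyl organometallics.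

**Step 3**
Reactants: 12 (3R)-3-{[(4-methoxybenzyl)oxy]methyl}-4,4-dimethyl-2-methylidenecyclohexan-1-one
Product: 14 (3S,8S)-8-{[(4-methoxybenzyl)oxy]methyl}-7,7-dimethyl-1-oxaspiro[2.5]octan-4-one (epoxide oxygen cis to CH2OPMB), via bromohydrin 13 (not isolated)
Conditions: NBS, THF/H2O (4:1), 0 °C; then K2CO3, MeOH, 0 °C → rt
Reagents that add atoms: water (O)
Why: Bromohydrin formation (Br to C10 from the face away from the C5 side chain, water to C20) followed by Darzens-type ring closure with inversion at C10 places the epoxide oxygen cis to the C5 side chain.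

**Step 4**
Reactants: 15 prop-2-yn-1-ol; 16 allylmagnesium bromide
Product: 18 (2Z)-2-(iodomethylidene)pent-4-en-1-ol, via alkenylmagnesium chelate 17 (not isolated)
Conditions: 16 (2.2 equiv), CuI (10 mol %), Et2O, 0 °C → rt; then I2, THF, −40 °C; 1 M HCl work-up
Reagents that add atoms: iodine (II)
Why: Hydroxyl-directed anti-carbomagnesiation of the propargylic alkoxide (allyl to C2, magnesium to C3 in a five-membered chelate) and iodinolysis with retention give the (Z)-iodide.

**Step 5**
Reactants: 18 (2Z)-2-(iodomethylidene)pent-4-en-1-ol; 14 spiro-epoxy ketone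
Product: 21 (3S,4R,8S)-4-[(1Z)-2-(hydroxymethyl)penta-1,4-dien-1-yl]-8-{[(4-methoxybenzyl)oxy]methyl}-7,7-dimethyl-1-oxaspiro[2.5]octan-4-ol, via dilithio reagent 19 (not isolated), via organocerium reagent 20 (not isolated)
Conditions: 18, t-BuLi (3.0 equiv), Et2O, −78 °C; CeCl3, THF, −78 °C; then 14, −78 °C; aq NH4Cl
Reagents that add atoms: none
Why: Organocerium 1,2-addition (no enolisation) follows Felkin–Anh/Cornforth control, attacking C1 anti to the axial epoxide C–O bond and away from the C5 side chain, so the alkenyl group ends anti-periplanar to the epoxide oxygen.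

**Step 6**
Reactants: 21 epoxy diol
Product: 24 keto diol (C10 quaternary; alkenyl C9 trans and CH2OH C20 cis to the C5 side chain), via bis(trimethylsilyl) ether 22 (not isolated), via rearranged silyl ether 23 (not isolated)
Conditions: TMSOTf (2.4 equiv), 2,6-lutidine (3 equiv), CH2Cl2, −78 → −40 °C; then 1 M HCl, MeOH, 0 °C
Reagents that add atoms: none
Why: Lewis-acid semipinacol rearrangement of a 2,3-epoxy silyl ether (Suzuki–Tsuchihashi type), in which the alkenyl group shifts from C1 to C10 anti to the breaking C10–O bond with inversion at C10, forming the C9–C10 bond and the quaternary centre while C1 becomes the ketone; the cis CH2OPMB oxygen cannot attack from the rear and methanolysis removes the silyl groups.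

**Step 7**
Reactants: 24 keto diol
Product: 27 4-allyl-11-{[(4-methoxybenzyl)oxy]methyl}-10,10-dimethyl-2-oxaspiro[5.5]undec-4-ene-3,7-dione (C10 and C5 as in 24), via hydroxy enal 25 (not isolated), via lactol 26 (not isolated)
Conditions: MnO2 (20 equiv), CH2Cl2, rt
Reagents that add atoms: none
Why: Oxidative lactonisation in which MnO2 oxidises only the allylic alcohol, the (Z)-enal closes on the C20 hydroxyl and the lactol is oxidised on to the α,β-unsaturated δ-lactone; no stereocentre changes.

**Step 8**
Reactants: 27 unsaturated spirolactone; 16 allylmagnesium bromide; 28 2-bromoprop-2-enal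
Product: 32 aldol lactone (C9 allyl cis to C1; C8 bearing allyl and CH(OH)C(Br)=CH2; C15 as in the target), via allylcopper 29 (not isolated), via ketene silyl acetal 30 (not isolated), via silyl aldol ether 31 (not isolated)
Conditions: 16, CuBr·SMe2, THF, −78 °C; 27, TMSCl, −78 °C; then 28, TMSOTf (10 mol %), CH2Cl2, −78 °C; then 1 M HCl, THF, 0 °C
Reagents that add atoms: none
Why: TMSCl-accelerated copper conjugate allylation from the lactone face away from C5 sets C9, and the regiodefined ketene silyl acetal then undergoes a Mukaiyama aldol anti to the new allyl group (C8 quaternary) through an open transition state that keeps the bromovinyl group away from C9 (C15).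

**Step 9**
Reactants: 32 aldol lactone
Product: 33 cyclohexene-fused lactone (ring C closed; C12=C13)
Conditions: second-generation Grubbs catalyst (5 mol %), CH2Cl2, 40 °C
Reagents that add atoms: none
Why: Ring-closing metathesis of the cis C8/C9 allyl groups gives the cis-fused cyclohexene, the 2-bromoallyl alkene being inert; no stereocentre changes.

**Step 10**
Reactants: 33 cyclohexene-fused lactone
Product: 34 tetracyclic 15-hydroxy-16-methylidene lactone (bicyclo[3.2.1]octane formed; C6 O-PMB; ring A saturated ketone)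
Conditions: Bu3SnH (1.5 equiv, 0.05 M), AIBN (10 mol %), PhH, 80 °C
Reagents that add atoms: none
Why: Tin hydride radical cyclisation in which the C16 vinyl radical closes 5-exo onto C13 from the face of its C8 tether (which fixes C13), and the high hydride concentration reduces the C12 radical before homoallyl rearrangement.

**Step 11**
Reactants: 34 tetracyclic lactone
Product: 37 1-oxo-2-ene 6,15-diol (C16=C17 methylidene intact), via bis-silyl compound 35 (not isolated), via silyl-protected enone 36 (not isolated)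
Conditions: LDA (2.5 equiv), TMSCl, THF, −78 °C; then DDQ (3 equiv), 2,6-lutidine, CH2Cl2, 0 °C → rt; then pH 7 buffer, rt; 1 M HCl work-up
Reagents that add atoms: none
Why: Regiospecific enol silylation (C2 is the only enolisable position) and DDQ dehydrosilylation give the C2=C3 enone, and wet DDQ then cleaves the PMB ether oxidatively; no stereocentre is touched.

**Step 12**
Reactants: 37 enone diol
Product: 38 CNP0546915.1 (6,15,16,17-tetrahydroxy-1-oxo-6,7-seco-ent-kaur-2-en-7,20-olide, stereochemistry as in the given SMILES)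
Conditions: OsO4 (2 mol %), NMO, acetone/H2O (4:1), 0 °C
Reagents that add atoms: N-methylmorpholine N-oxide (C[N+]1([O-])CCOCC1); water (O)
Why: Upjohn dihydroxylation in which OsO4 adds to the strained 1,1-disubstituted C16=C17 alkene (the hindered, electron-poor enone alkene is left) from the exo face anti to the allylic 15-OH, setting C16.

## Compound list

1 | 2-methylpropanal (isobutyraldehyde) | CC(C)C=O | starting material
2 | but-3-en-2-one (methyl vinyl ketone) | CC(=O)C=C | starting material
3 | 2,2-dimethyl-5-oxohexanal | CC(=O)CCC(C)(C)C=O | intermediate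
4 | 3-hydroxy-4,4-dimethylcyclohexan-1-one (racemic ketol) | CC1(C)CCC(=O)CC1O | intermediate
5 | 4,4-dimethylcyclohex-2-en-1-one | CC1(C)CCC(=O)C=C1 | intermediate
6 | 1-[(chloromethoxy)methyl]-4-methoxybenzene (PMB chloromethyl ether) | COc1ccc(COCCl)cc1 | starting material
7 | N,N-dimethylmethylideneammonium chloride | C=[N+](C)C.[Cl-] | starting material
8 | {[(4-methoxybenzyl)oxy]methyl}magnesium chloride | COc1ccc(COC[Mg]Cl)cc1 | intermediate
9 | chloromagnesium C1–C10 enolate of the conjugate adduct (C5 set) | CC1(C)CCC(O[Mg]Cl)=C[C@@H]1COCc2ccc(OC)cc2 | intermediate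
10 | (2R,3S)-2-[(dimethylamino)methyl]-3-{[(4-methoxybenzyl)oxy]methyl}-4,4-dimethylcyclohexan-1-one (trans Mannich base) | CC1(C)CCC(=O)[C@@H](CN(C)C)[C@@H]1COCc2ccc(OC)cc2 | intermediate
11 | trimethylammonium iodide of 10 | CC1(C)CCC(=O)[C@@H](C[N+](C)(C)C)[C@@H]1COCc2ccc(OC)cc2.[I-] | intermediate
12 | (3R)-3-{[(4-methoxybenzyl)oxy]methyl}-4,4-dimethyl-2-methylidenecyclohexan-1-one | CC1(C)CCC(=O)C(=C)[C@@H]1COCc2ccc(OC)cc2 | intermediate
13 | 2-bromo-2-(hydroxymethyl) ketone from 12 (Br trans to CH2OPMB) | CC1(C)CCC(=O)[C@](Br)(CO)[C@@H]1COCc2ccc(OC)cc2 | intermediate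
14 | (3S,8S)-8-{[(4-methoxybenzyl)oxy]methyl}-7,7-dimethyl-1-oxaspiro[2.5]octan-4-one (epoxide O cis to CH2OPMB) | CC1(C)CCC(=O)[C@@]2(CO2)[C@@H]1COCc3ccc(OC)cc3 | intermediate
15 | prop-2-yn-1-ol | OCC#C | starting material
16 | allylmagnesium bromide | C=CC[Mg]Br | starting material
17 | (Z)-2-allyl-3-(bromomagnesio)prop-2-en-1-olate magnesium bromide (chelate) | Br[Mg]/C=C(\CO[Mg]Br)CC=C | intermediate
18 | (2Z)-2-(iodomethylidene)pent-4-en-1-ol | I/C=C(\CO)CC=C | intermediate
19 | dilithio reagent from 18 (Z; C-Li cis to CH2OLi) | [Li]/C=C(\CO[Li])CC=C | intermediate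
20 | dichlorocerium alkenyl reagent from 19 | Cl[Ce](Cl)/C=C(\CO[Li])CC=C | intermediate
21 | (3S,4R,8S)-4-[(1Z)-2-(hydroxymethyl)penta-1,4-dien-1-yl]-8-{[(4-methoxybenzyl)oxy]methyl}-7,7-dimethyl-1-oxaspiro[2.5]octan-4-ol (alkenyl trans, OH cis to the epoxide O) | CC1(C)CC[C@@](O)(/C=C(\CO)CC=C)[C@@]2(CO2)[C@@H]1COCc3ccc(OC)cc3 | intermediate
22 | bis(trimethylsilyl) ether of 21 | CC1(C)CC[C@@](O[Si](C)(C)C)(/C=C(\CO[Si](C)(C)C)CC=C)[C@@]2(CO2)[C@@H]1COCc3ccc(OC)cc3 | intermediate
23 | rearranged ketone, C7 and C20 hydroxyls as TMS ethers | CC1(C)CCC(=O)[C@](/C=C(\CO[Si](C)(C)C)CC=C)(CO[Si](C)(C)C)[C@@H]1COCc2ccc(OC)cc2 | intermediate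
24 | keto diol: 2-(hydroxymethyl)-2-[(1Z)-2-(hydroxymethyl)penta-1,4-dien-1-yl]-3-{[(4-methoxybenzyl)oxy]methyl}-4,4-dimethylcyclohexan-1-one (alkenyl trans, CH2OH cis to CH2OPMB) | CC1(C)CCC(=O)[C@](/C=C(\CO)CC=C)(CO)[C@@H]1COCc2ccc(OC)cc2 | intermediate
25 | (Z)-enal from 24 (C7 aldehyde, C20 OH free) | CC1(C)CCC(=O)[C@](/C=C(\C=O)CC=C)(CO)[C@@H]1COCc2ccc(OC)cc2 | intermediate
26 | lactol from 25 (C7 hemiacetal, epimer mixture) | CC1(C)CCC(=O)[C@]2(COC(O)C(CC=C)=C2)[C@@H]1COCc3ccc(OC)cc3 | intermediate
27 | 4-allyl-11-{[(4-methoxybenzyl)oxy]methyl}-10,10-dimethyl-2-oxaspiro[5.5]undec-4-ene-3,7-dione (spiro C10 and C5 as in the target) | CC1(C)CCC(=O)[C@]2(COC(=O)C(CC=C)=C2)[C@@H]1COCc3ccc(OC)cc3 | intermediate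
28 | 2-bromoprop-2-enal | C=C(Br)C=O | starting material
29 | allylcopper | C=CC[Cu] | intermediate
30 | ketene trimethylsilyl acetal of the C9-allylated lactone | CC1(C)CCC(=O)[C@]2(COC(O[Si](C)(C)C)=C(CC=C)[C@H]2CC=C)[C@@H]1COCc3ccc(OC)cc3 | intermediate
31 | 15-O-trimethylsilyl ether of 32 | CC1(C)CCC(=O)[C@]2(COC(=O)[C@](CC=C)([C@H](O[Si](C)(C)C)C(Br)=C)[C@H]2CC=C)[C@@H]1COCc3ccc(OC)cc3 | intermediate
32 | aldol lactone: C8 quaternary with allyl and 2-bromo-1-hydroxyallyl groups, C9 allyl cis to the C8 allyl and to C1 | CC1(C)CCC(=O)[C@]2(COC(=O)[C@](CC=C)([C@H](O)C(Br)=C)[C@H]2CC=C)[C@@H]1COCc3ccc(OC)cc3 | intermediate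
33 | cis-fused cyclohexene lactone (C12=C13) carrying the 2-bromo-1-hydroxyallyl group on C8 | CC1(C)CCC(=O)[C@]2(COC(=O)[C@]3(CC=CC[C@@H]23)[C@H](O)C(Br)=C)[C@@H]1COCc4ccc(OC)cc4 | intermediate
34 | 15-hydroxy-16-methylidene tetracyclic lactone, C6 O-PMB, ring A saturated ketone | CC1(C)CCC(=O)[C@]2(COC(=O)[C@@]34C[C@@H](CC[C@@H]23)C(=C)[C@H]4O)[C@@H]1COCc5ccc(OC)cc5 | intermediate
35 | C1–C2 trimethylsilyl enol ether and 15-O-TMS ether of 34 | CC1(C)CC=C(O[Si](C)(C)C)[C@]2(COC(=O)[C@@]34C[C@@H](CC[C@@H]23)C(=C)[C@H]4O[Si](C)(C)C)[C@@H]1COCc5ccc(OC)cc5 | intermediate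
36 | 1-oxo-2-ene, 15-O-TMS, 6-O-PMB | CC1(C)C=CC(=O)[C@]2(COC(=O)[C@@]34C[C@@H](CC[C@@H]23)C(=C)[C@H]4O[Si](C)(C)C)[C@@H]1COCc5ccc(OC)cc5 | intermediate
37 | 6,15-dihydroxy-1-oxo-6,7-seco-ent-kaura-2,16-dien-7,20-olide | CC1(C)C=CC(=O)[C@]2(COC(=O)[C@@]34C[C@@H](CC[C@@H]23)C(=C)[C@H]4O)[C@@H]1CO | intermediate
38 | CNP0546915.1 | CC1(C)C=CC(=O)[C@]2(COC(=O)[C@@]34C[C@@H](CC[C@@H]23)[C@@](O)(CO)[C@H]4O)[C@@H]1CO | target

## Step count and risks

Total step count: 12. Longest linear sequence: 11 (steps 1, 2, 3, 5, 6, 7, 8, 9, 10, 11, 12; step 4 is the one-step branch).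

**Step 2 (proposed new conjugate addition).** The uncatalysed 1,2-addition of the Grignard reagent or a low ee could defeat it. The fallback sets out from 5 and comes back at 12. Reagent 8 is added to 5 with CuBr·SMe2 and no chiral ligand, a known type of racemic copper-mediated conjugate addition of alkoxymethyl organometallics, and the Mannich/elimination sequence is completed as before to give racemic 3-{[(4-methoxybenzyl)oxy]methyl}-4,4-dimethyl-2-methylidenecyclohexan-1-one F1. Preparative chromatography on a chiral stationary phase (cellulose tris(3,5-dimethylphenylcarbamate)) then delivers the (3R) enantiomer 12.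

**Step 6 (semipinacol shift).** Ring contraction or capture of C10 by the C7 oxygen could compete with alkenyl migration. The fallback avoids the rearrangement, sets out from 14 and comes back at 27. Isomerisation of 14 with Pd(PPh3)4/dppe (toluene, 80 °C) gives the 2-(hydroxymethylidene) ketone F2. Its caesium enolate (Cs2CO3, DMF) undergoes addition–elimination with ethyl (Z)-3-iodoacrylate on the face away from the C5 side chain to give the C-vinylated keto aldehyde F3. NaBH4 (MeOH, −78 °C) reduces only the aldehyde, and the alkoxide closes on the (Z)-ester to give the unsubstituted unsaturated spirolactone F4. α-Iodination (I2, pyridine, CH2Cl2) gives the α-iodo lactone F5, and Stille coupling with allyltributylstannane (Pd2(dba)3, AsPh3, CuI, DMF) returns 27.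

**Step 8 (conjugate allylation–aldol).** The β-carbon is hindered, allylcopper may attack the C1 ketone, and the C15 selectivity rests on an open transition state. The fallback sets out from 27 and comes back at 32. PhSeSiMe3 with catalytic TMSOTf (CH2Cl2, −78 °C) adds selenium to C9 and gives a β-seleno ketene silyl acetal, which is taken into the same TMSOTf-catalysed Mukaiyama aldol with 28 to give the 9-(phenylselanyl) aldol lactone F6. Keck radical allylation of F6 (allyltributylstannane, AIBN, PhH, 80 °C) then brings the allyl group to C9 from the face away from C5 and C15 and returns 32.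

Further compounds
F1 | step 2 | racemic 3-{[(4-methoxybenzyl)oxy]methyl}-4,4-dimethyl-2-methylidenecyclohexan-1-one | CC1(C)CCC(=O)C(=C)C1COCc2ccc(OC)cc2
F2 | step 6 | (3R)-2-(hydroxymethylidene)-3-{[(4-methoxybenzyl)oxy]methyl}-4,4-dimethylcyclohexan-1-one (enol form of the 2-formyl ketone) | CC1(C)CCC(=O)C(=CO)[C@@H]1COCc2ccc(OC)cc2
F3 | step 6 | ethyl (2Z)-3-(1-formyl-6-{[(4-methoxybenzyl)oxy]methyl}-5,5-dimethyl-2-oxocyclohexyl)prop-2-enoate (vinyl group trans, CHO cis to CH2OPMB) | CC1(C)CCC(=O)[C@](/C=C\C(=O)OCC)(C=O)[C@@H]1COCc2ccc(OC)cc2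
F4 | step 6 | 11-{[(4-methoxybenzyl)oxy]methyl}-10,10-dimethyl-2-oxaspiro[5.5]undec-4-ene-3,7-dione (27 without the allyl group) | CC1(C)CCC(=O)[C@]2(COC(=O)C=C2)[C@@H]1COCc3ccc(OC)cc3
F5 | step 6 | 4-iodo-11-{[(4-methoxybenzyl)oxy]methyl}-10,10-dimethyl-2-oxaspiro[5.5]undec-4-ene-3,7-dione | CC1(C)CCC(=O)[C@]2(COC(=O)C(I)=C2)[C@@H]1COCc3ccc(OC)cc3
F6 | step 8 | 9-(phenylselanyl) analogue of 32 (SePh in place of the C9 allyl group, same configuration) | CC1(C)CCC(=O)[C@]2(COC(=O)[C@](CC=C)([C@H](O)C(Br)=C)[C@H]2[Se]c3ccccc3)[C@@H]1COCc4ccc(OC)cc4
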